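In a one-step world G turns straight into Q, and a run of readings reduces to one number: how fast the line climbs.

| flask | G | D | remark | time |
|---|---|---|---|---|
| birch | 45 mM | 7.6 mM (held) | run made earlier |  |
| flask | 30 mM | 7.6 mM (held) |  | 3.0 d |

- birch (time / h: Q / %): 1.00: 0; 2.00: 0.9; 3.00: 2.6; 4.00: 4.7; 5.00: 6.6; 6.00: 9.1; 8.00: 13.0

(scatter of a reading: 0.5 percentage points)

- at the start none of D is in solution
- X is what D becomes in solution

* how much Q there is at 3.0 d, in percent of the G charged
* concentration of X in solution at 40 h, in percent of saturation
* the change that raises the amount of Q at 3.0 d, in percent of the G charged most ("none" if none brings more than 2 percentage points) (summer / midnight / none)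
* amount of Q at 3.0 d, in percent of the G charged, after summer

- summer: doubling the saturation concentration of D, all else as stated
- midnight: doubling the transfer coefficient of D, all else as stated

Take the birch run and replace its curve by its mean slope, from the reading at 2.00 h to the one at 8.00 h. At that slope, one whole charge takes 49.6 h; call this the clearing time. Followed back to zero Q, the line leaves a lag of 1.55 h. The replacement costs little: at 5.00 h the line stands 0.35 percentage points above the reading, less than the scatter of 0.5 points.

Yet this same line gives 142% of the charge at 3.0 d, so a good fit yields an impossible number. Both stand, since the readings end at 11.1% of the asked time, with Q at 13.0%. Lag plus clearing time is 51.1 h, shorter than 3.0 d, so the curve must bend inside the asked time. My own reckoning, in percent of the charge although the flask holds 30 mM of G against 45 mM, therefore trusts the line while G lasts and gives no number for 3.0 d.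

The forecast gives 86% of Q, c(X) at 90% of saturation at 40 h, summer as the best change and 98% after it, reading the run as “X + G → Q, second order, with X consumed”.

The flask gives 15.5% of Q, c(X) at >99.9% of saturation at 40 h, and 14.5% after summer. Summer moves Q by −0.95 points and midnight by −0.74 points, so the choice is none.

    J ⇌ E (K = 2.00, k = 6.60 × 10⁻⁶ s⁻¹)
    D ⇌ X, rate k2*(csat - [X]) (kL = 1.10 × 10⁻⁴ s⁻¹)
    J → L (k = 1.70 × 10⁻⁵ s⁻¹)
    J ⇌ Q (K = 1.90, k = 4.30 × 10⁻⁵ s⁻¹)
    G + X → J + Z (k = 0.0190 L mol⁻¹ s⁻¹)

On this flask the line gives 33.2% at 0.750 d, where Q stands at 37.3%. By 1.50 d, G, the limiting reagent, stands at 0% and Q has come down to 30.5%. The flask is not at rest at 3.0 d, where it holds Q at 15.5% and L at 63.3%. Left until 30.0 d, ten times as long, it holds Q at 0.0655% and L at 99.7%.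

For the neighbour flask read at 30 h, the clearing time puts the line at 57.4%, under the whole charge but with G already at 0.011%. That flask gives 34.4%.

The runs were generated by integration with made-up constants; the scatter is artificial.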